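**Retrosynthetic overview**
1. The strategy rests on ring C: its C2–C3–C4 chain with oxygen on C4 is the C3–C4–C5–O1 edge of a 3,5-diarylisoxazole (nitrogen on the future C2). Ring A has two equivalent oxygens (C5–OH and O1 on C8a) flanking C4a, so it can enter as a mirror-symmetric 2,6-bis(benzyloxy)-3,4,5-trimethoxyphenyl alkyne.
2. Disconnections: O1–C2 (phenol onto enaminone, loss of NH3) and N–O (hydrogenolysis) lead back to an isoxazol-4-ol; C3–OH leads back to isoxazole C4–H (iodination, borylation–oxidation); the isoxazole is split into a ring B nitrile oxide and a ring A terminal alkyne.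
3. The alkyne comes from 2,3,4-trimethoxybenzaldehyde (C5 bromination, Baeyer–Villiger, Br to OH, ortho-formylation, Ohira–Bestmann); the dipole comes from 3-hydroxy-4,5-dimethoxybenzaldehyde (benzylation, oxime, chlorination).
4. Ring order: rings A and B are bought; the isoxazole is closed in step 11; ring C is closed last, in step 14.

Key step: step 11

Remark: the target has no stereocentre; the only stereo elements on the way are C=N and C=C geometries that do not persist in the product.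

**Route**

Step 1
Reactants: 1 2,3,4-trimethoxybenzaldehyde
Product: 2 5-bromo-2,3,4-trimethoxybenzaldehyde
Conditions: NBS, DMF, rt
Reagents that add atoms: N-bromosuccinimide, O=C1CCC(=O)N1Br
Why: Electrophilic aromatic bromination should go to C5, which is ortho to the C4 methoxy, para to the C2 methoxy and meta to the formyl group.

Step 2
Reactants: 2 5-bromo-2,3,4-trimethoxybenzaldehyde
Product: 4 5-bromo-2,3,4-trimethoxyphenol, via bromotrimethoxyphenyl formate 3 (not isolated)
Conditions: mCPBA, CH2Cl2, 0 °C to rt; then K2CO3 (cat.), MeOH, rt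
Reagents that add atoms: 3-chloroperoxybenzoic acid, OOC(=O)c1cccc(Cl)c1
Why: Baeyer–Villiger (Dakin-type) oxidation, in which the electron-rich aryl group migrates to give the aryl formate that mild methanolysis cleaves to the phenol.

Step 3
Reactants: 4 5-bromo-2,3,4-trimethoxyphenol
Product: 5 1-(benzyloxy)-5-bromo-2,3,4-trimethoxybenzene
Conditions: BnBr, K2CO3, DMF, rt
Reagents that add atoms: benzyl bromide, BrCc1ccccc1
Why: Williamson ether synthesis on an unhindered phenoxide.

Step 4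
Reactants: 5 1-(benzyloxy)-5-bromo-2,3,4-trimethoxybenzene
Product: 8 5-(benzyloxy)-2,3,4-trimethoxyphenol, via aryllithium 6 (not isolated), via dimethyl arylboronate 7 (not isolated)
Conditions: n-BuLi, THF, −78 °C; B(OMe)3, −78 °C to rt; then AcOH, 30% H2O2, 0 °C to rt
Reagents that add atoms: hydrogen peroxide, OO
Why: Bromine–lithium exchange at −78 °C is faster than any attack on the benzyl ether, and borate trapping followed by oxidative 1,2-aryl shift (boronate oxidation) is the standard ArBr to ArOH sequence.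

Step 5
Reactants: 8 5-(benzyloxy)-2,3,4-trimethoxyphenol
Product: 9 6-(benzyloxy)-2-hydroxy-3,4,5-trimethoxybenzaldehyde
Conditions: MgCl2, Et3N, paraformaldehyde, MeCN, reflux
Reagents that add atoms: paraformaldehyde (formaldehyde), C=O
Why: Casnati–Skattebøl ortho-formylation delivers formaldehyde from the magnesium phenoxide to the ortho carbon, and the only free ring position is that ortho carbon.

Step 6
Reactants: 9 6-(benzyloxy)-2-hydroxy-3,4,5-trimethoxybenzaldehyde
Product: 10 2,6-bis(benzyloxy)-3,4,5-trimethoxybenzaldehyde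
Conditions: BnBr, K2CO3, DMF, 60 °C
Reagents that add atoms: benzyl bromide, BrCc1ccccc1
Why: Williamson ether synthesis; warming overcomes the hydrogen bond of the phenol to the aldehyde.

Step 7
Reactants: 10 2,6-bis(benzyloxy)-3,4,5-trimethoxybenzaldehyde
Product: 11 1,3-bis(benzyloxy)-2-ethynyl-4,5,6-trimethoxybenzene
Conditions: dimethyl (1-diazo-2-oxopropyl)phosphonate, K2CO3, MeOH–THF, rt
Reagents that add atoms: dimethyl (1-diazo-2-oxopropyl)phosphonate (Ohira–Bestmann reagent), CC(=O)C(=[N+]=[N-])P(=O)(OC)OC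
Why: Ohira–Bestmann (Seyferth–Gilbert) homologation, in which the diazoalkene loses N2 and a 1,2-hydrogen shift of the alkylidene carbene gives the terminal alkyne under conditions that leave the ethers untouched.

Step 8
Reactants: 12 3-hydroxy-4,5-dimethoxybenzaldehyde
Product: 13 3-(benzyloxy)-4,5-dimethoxybenzaldehyde
Conditions: BnBr, K2CO3, DMF, rt
Reagents that add atoms: benzyl bromide, BrCc1ccccc1
Why: Williamson ether synthesis; the benzyl group masks the ring B phenol until the final hydrogenolysis.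

Step 9
Reactants: 13 3-(benzyloxy)-4,5-dimethoxybenzaldehyde
Product: 14 (E)-3-(benzyloxy)-4,5-dimethoxybenzaldehyde oxime
Conditions: NH2OH·HCl, NaOAc, EtOH–H2O, rt
Reagents that add atoms: hydroxylamine hydrochloride, NO.Cl
Why: Oxime condensation of an aryl aldehyde, which should give the E isomer under thermodynamic control.

Step 10
Reactants: 14 (E)-3-(benzyloxy)-4,5-dimethoxybenzaldehyde oxime
Product: 15 (Z)-3-(benzyloxy)-N-hydroxy-4,5-dimethoxybenzimidoyl chloride
Conditions: NCS, DMF, rt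
Reagents that add atoms: N-chlorosuccinimide, O=C1CCC(=O)N1Cl
Why: Chlorination of the aldoxime carbon with NCS in DMF is the standard route to hydroximoyl chlorides and is faster than ring chlorination, also for alkoxy-substituted benzaldoximes.

Step 11
Reactants: 15 (Z)-3-(benzyloxy)-N-hydroxy-4,5-dimethoxybenzimidoyl chloride; 11 1,3-bis(benzyloxy)-2-ethynyl-4,5,6-trimethoxybenzene
Product: 17 3-[3-(benzyloxy)-4,5-dimethoxyphenyl]-5-[2,6-bis(benzyloxy)-3,4,5-trimethoxyphenyl]isoxazole, via 3-(benzyloxy)-4,5-dimethoxybenzonitrile oxide 16 (not isolated)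
Conditions: 15 (1.5 equiv), Et3N (slow addition), CH2Cl2, rt to 40 °C
Reagents that add atoms: none
Why: Et3N dehydrochlorinates 15 to nitrile oxide 16, which adds to the terminal alkyne 11 in a concerted, asynchronous (3+2) cycloaddition, the Huisgen nitrile oxide–alkyne reaction that is well known for 3,5-diarylisoxazoles. The isoxazole is closed intermolecularly by forming two bonds at once, nitrile oxide carbon to the terminal alkyne carbon (future C2–C3 of ring C) and oxide oxygen to the aryl-bearing alkyne carbon (future C4–O). No stereocentre is formed. The step needs regioselectivity, and the terminal alkyne secures it: the unsubstituted carbon carries the larger HOMO coefficient and is unhindered, so it takes the aryl-bearing dipole carbon, while only the small oxygen terminus must approach the carbon shielded by the two ortho benzyloxy groups. It also needs cycloaddition to outrun dimerisation of 16 to the furoxan, which slow addition of base and an excess of 15 should ensure.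

Step 12
Reactants: 17 3-[3-(benzyloxy)-4,5-dimethoxyphenyl]-5-[2,6-bis(benzyloxy)-3,4,5-trimethoxyphenyl]isoxazole
Product: 18 3-[3-(benzyloxy)-4,5-dimethoxyphenyl]-5-[2,6-bis(benzyloxy)-3,4,5-trimethoxyphenyl]-4-iodoisoxazole
Conditions: NIS, TFA (cat.), MeCN, 0 °C to rt
Reagents that add atoms: N-iodosuccinimide, O=C1CCC(=O)N1I
Why: Electrophilic aromatic iodination at isoxazole C4, the β-carbon of the ring enol ether and the only CH of the heterocycle, while ring A has no free position and the two CH positions of ring B are hindered and deactivated by the isoxazolyl group.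

Step 13
Reactants: 18 3-[3-(benzyloxy)-4,5-dimethoxyphenyl]-5-[2,6-bis(benzyloxy)-3,4,5-trimethoxyphenyl]-4-iodoisoxazole
Product: 21 3-[3-(benzyloxy)-4,5-dimethoxyphenyl]-5-[2,6-bis(benzyloxy)-3,4,5-trimethoxyphenyl]isoxazol-4-ol, via isoxazol-4-ylmagnesium chloride 19 (not isolated), via dimethyl isoxazol-4-ylboronate 20 (not isolated)
Conditions: iPrMgCl·LiCl, THF, −40 °C; B(OMe)3, −40 °C to rt; then AcOH, 30% H2O2, 0 °C to rt
Reagents that add atoms: hydrogen peroxide, OO
Why: Iodine–magnesium exchange on a 3,5-disubstituted 4-iodoisoxazole gives a Grignard reagent that is stable at low temperature, and borate trapping with boronate oxidation converts the carbon–iodine bond into the C4 hydroxyl without touching the N–O bond or the benzyl ethers.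

Step 14
Reactants: 21 3-[3-(benzyloxy)-4,5-dimethoxyphenyl]-5-[2,6-bis(benzyloxy)-3,4,5-trimethoxyphenyl]isoxazol-4-ol
Product: 23 3,5-dihydroxy-2-(3-hydroxy-4,5-dimethoxyphenyl)-6,7,8-trimethoxy-4H-chromen-4-one (3-demethyldigicitrin), via hydroxy enaminone 22 (not isolated)
Conditions: H2 (1 atm), 10% Pd/C, EtOAc–MeOH, rt; filter under Ar; then 2 M HCl, EtOH, 70 °C
Reagents that add atoms: none
Why: Proposed new method: hydrogenolysis over Pd/C should cleave the three benzyl ethers and the weak N–O bond to give the chelated 2-hydroxy enaminone 22, in which either of the two equivalent ortho phenols of ring A adds to the protonated enamine carbon (6-endo addition–elimination) and ammonia is lost, so that isoxazole C3, C4 and C5 become C2, C3 and C4 of ring C with the C3 hydroxyl already in place; the closest known reaction type is the hydrogenolytic opening of 3,5-diarylisoxazoles to enaminones and their acid cyclisation to flavones, which is not known for an isoxazol-4-ol.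

**Compound list**
1 | 2,3,4-trimethoxybenzaldehyde | COc1ccc(C=O)c(OC)c1OC | starting material
2 | 5-bromo-2,3,4-trimethoxybenzaldehyde | COc1c(Br)cc(C=O)c(OC)c1OC | intermediate
3 | 5-bromo-2,3,4-trimethoxyphenyl formate | COc1c(Br)cc(OC=O)c(OC)c1OC | intermediate
4 | 5-bromo-2,3,4-trimethoxyphenol | COc1c(Br)cc(O)c(OC)c1OC | intermediate
5 | 1-(benzyloxy)-5-bromo-2,3,4-trimethoxybenzene | COc1c(Br)cc(OCc2ccccc2)c(OC)c1OC | intermediate
6 | [5-(benzyloxy)-2,3,4-trimethoxyphenyl]lithium | [Li]c1cc(OCc2ccccc2)c(OC)c(OC)c1OC | intermediate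
7 | dimethyl [5-(benzyloxy)-2,3,4-trimethoxyphenyl]boronate | COB(OC)c1cc(OCc2ccccc2)c(OC)c(OC)c1OC | intermediate
8 | 5-(benzyloxy)-2,3,4-trimethoxyphenol | COc1c(O)cc(OCc2ccccc2)c(OC)c1OC | intermediate
9 | 6-(benzyloxy)-2-hydroxy-3,4,5-trimethoxybenzaldehyde | COc1c(O)c(C=O)c(OCc2ccccc2)c(OC)c1OC | intermediate
10 | 2,6-bis(benzyloxy)-3,4,5-trimethoxybenzaldehyde | COc1c(OCc2ccccc2)c(C=O)c(OCc2ccccc2)c(OC)c1OC | intermediate
11 | 1,3-bis(benzyloxy)-2-ethynyl-4,5,6-trimethoxybenzene | C#Cc1c(OCc2ccccc2)c(OC)c(OC)c(OC)c1OCc1ccccc1 | intermediate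
12 | 3-hydroxy-4,5-dimethoxybenzaldehyde | COc1cc(C=O)cc(O)c1OC | starting material
13 | 3-(benzyloxy)-4,5-dimethoxybenzaldehyde | COc1cc(C=O)cc(OCc2ccccc2)c1OC | intermediate
14 | (E)-3-(benzyloxy)-4,5-dimethoxybenzaldehyde oxime | COc1cc(/C=N/O)cc(OCc2ccccc2)c1OC | intermediate
15 | (Z)-3-(benzyloxy)-N-hydroxy-4,5-dimethoxybenzimidoyl chloride | COc1cc(/C(Cl)=N/O)cc(OCc2ccccc2)c1OC | intermediate
16 | 3-(benzyloxy)-4,5-dimethoxybenzonitrile oxide | COc1cc(C#[N+][O-])cc(OCc2ccccc2)c1OC | intermediate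
17 | 3-[3-(benzyloxy)-4,5-dimethoxyphenyl]-5-[2,6-bis(benzyloxy)-3,4,5-trimethoxyphenyl]isoxazole | COc1cc(-c2cc(-c3c(OCc4ccccc4)c(OC)c(OC)c(OC)c3OCc3ccccc3)on2)cc(OCc2ccccc2)c1OC | intermediate
18 | 3-[3-(benzyloxy)-4,5-dimethoxyphenyl]-5-[2,6-bis(benzyloxy)-3,4,5-trimethoxyphenyl]-4-iodoisoxazole | COc1cc(-c2noc(-c3c(OCc4ccccc4)c(OC)c(OC)c(OC)c3OCc3ccccc3)c2I)cc(OCc2ccccc2)c1OC | intermediate
19 | {3-[3-(benzyloxy)-4,5-dimethoxyphenyl]-5-[2,6-bis(benzyloxy)-3,4,5-trimethoxyphenyl]isoxazol-4-yl}magnesium chloride | COc1cc(-c2noc(-c3c(OCc4ccccc4)c(OC)c(OC)c(OC)c3OCc3ccccc3)c2[Mg]Cl)cc(OCc2ccccc2)c1OC | intermediate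
20 | dimethyl {3-[3-(benzyloxy)-4,5-dimethoxyphenyl]-5-[2,6-bis(benzyloxy)-3,4,5-trimethoxyphenyl]isoxazol-4-yl}boronate | COc1cc(-c2noc(-c3c(OCc4ccccc4)c(OC)c(OC)c(OC)c3OCc3ccccc3)c2B(OC)OC)cc(OCc2ccccc2)c1OC | intermediate
21 | 3-[3-(benzyloxy)-4,5-dimethoxyphenyl]-5-[2,6-bis(benzyloxy)-3,4,5-trimethoxyphenyl]isoxazol-4-ol | COc1cc(-c2noc(-c3c(OCc4ccccc4)c(OC)c(OC)c(OC)c3OCc3ccccc3)c2O)cc(OCc2ccccc2)c1OC | intermediate
22 | (E)-3-amino-1-(2,6-dihydroxy-3,4,5-trimethoxyphenyl)-2-hydroxy-3-(3-hydroxy-4,5-dimethoxyphenyl)prop-2-en-1-one (amino group cis to the ketone) | COc1cc(/C(N)=C(\O)C(=O)c2c(O)c(OC)c(OC)c(OC)c2O)cc(O)c1OC | intermediate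
23 | 3,5-dihydroxy-2-(3-hydroxy-4,5-dimethoxyphenyl)-6,7,8-trimethoxy-4H-chromen-4-one (3-demethyldigicitrin) | COc1cc(-c2oc3c(OC)c(OC)c(OC)c(O)c3c(=O)c2O)cc(O)c1OC | target

**Step count and risk**
Total steps: 14. Longest linear sequence: 11 steps (steps 1–7, then 11–14).

Steps most likely to fail:

Step 14. Under hydrogen the 2-hydroxy enaminone may tautomerise to an α-amino diketone and be reduced further, or the electron-rich amino enol may oxidise on handling before it cyclises. The fallback sets out from 17 and comes back at 23 by known chemistry. Isoxazole 17 is hydrogenolysed (H2, Pd/C, EtOAc–MeOH) to the (Z)-3-amino-1-(2,6-dihydroxy-3,4,5-trimethoxyphenyl)-3-(3-hydroxy-4,5-dimethoxyphenyl)prop-2-en-1-one F1. Acid (HCl, EtOH, 70 °C) closes it to the flavone 5-hydroxy-2-(3-hydroxy-4,5-dimethoxyphenyl)-6,7,8-trimethoxy-4H-chromen-4-one F2. Both phenols are benzylated (BnBr, K2CO3, DMF, 80 °C) to 5-(benzyloxy)-2-[3-(benzyloxy)-4,5-dimethoxyphenyl]-6,7,8-trimethoxy-4H-chromen-4-one F3. C3 is deprotonated with LiN(iPr)2 (THF, −78 °C) to the 3-lithioflavone F4, which is trapped with B(OMe)3 as the dimethyl flavon-3-ylboronate F5 and oxidised (AcOH, H2O2) to the 3-hydroxyflavone dibenzyl ether F6. Hydrogenolysis (H2, Pd/C) then gives 23.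

Step 11. Dimerisation of the nitrile oxide to the furoxan may outrun addition to the hindered, twisted aryl alkyne, or the regiochemistry may erode. The fallback sets out from 11 and 13 and comes back at 17. Alkyne 11 is converted with EtMgBr (THF) into the alkynylmagnesium bromide F7, which adds to aldehyde 13 to give the racemic propargylic alcohol F8. MnO2 (CH2Cl2) oxidises it to the ynone F9, and NH2OH·HCl with pyridine in MeOH gives the Z ynone oxime F10. AuCl3 (cat., CH2Cl2) then promotes 5-endo-dig cycloisomerisation of the oxime oxygen onto the alkyne, which puts nitrogen on the ring B carbon and gives 17.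

Step 12. Iodination of ring B ortho to its alkoxy groups may compete with attack at isoxazole C4. The fallback sets out from 11 and comes back at 21, so steps 12 and 13 are both replaced. Alkyne 11 is deprotonated (n-BuLi, THF, −78 °C) to the lithium acetylide F11 and borylated with 2-isopropoxy-4,4,5,5-tetramethyl-1,3,2-dioxaborolane (then HCl in Et2O) to the alkynyl pinacol boronate F12. Cycloaddition with nitrile oxide 16 (from 15 and Et3N) is known to place boron at C4 for substituted alkynylboronates and should give the isoxazol-4-yl pinacol boronate F13. Oxidation (H2O2, NaOH, THF, 0 °C) gives 21.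

**Further compounds**
F1 | step 14 | (Z)-3-amino-1-(2,6-dihydroxy-3,4,5-trimethoxyphenyl)-3-(3-hydroxy-4,5-dimethoxyphenyl)prop-2-en-1-one | COc1cc(/C(N)=C/C(=O)c2c(O)c(OC)c(OC)c(OC)c2O)cc(O)c1OC
F2 | step 14 | 5-hydroxy-2-(3-hydroxy-4,5-dimethoxyphenyl)-6,7,8-trimethoxy-4H-chromen-4-one | COc1cc(-c2cc(=O)c3c(O)c(OC)c(OC)c(OC)c3o2)cc(O)c1OC
F3 | step 14 | 5-(benzyloxy)-2-[3-(benzyloxy)-4,5-dimethoxyphenyl]-6,7,8-trimethoxy-4H-chromen-4-one | COc1cc(-c2cc(=O)c3c(OCc4ccccc4)c(OC)c(OC)c(OC)c3o2)cc(OCc2ccccc2)c1OC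
F4 | step 14 | {5-(benzyloxy)-2-[3-(benzyloxy)-4,5-dimethoxyphenyl]-6,7,8-trimethoxy-4-oxo-4H-chromen-3-yl}lithium | COc1cc(-c2oc3c(OC)c(OC)c(OC)c(OCc4ccccc4)c3c(=O)c2[Li])cc(OCc2ccccc2)c1OC
F5 | step 14 | dimethyl {5-(benzyloxy)-2-[3-(benzyloxy)-4,5-dimethoxyphenyl]-6,7,8-trimethoxy-4-oxo-4H-chromen-3-yl}boronate | COc1cc(-c2oc3c(OC)c(OC)c(OC)c(OCc4ccccc4)c3c(=O)c2B(OC)OC)cc(OCc2ccccc2)c1OC
F6 | step 14 | 5-(benzyloxy)-2-[3-(benzyloxy)-4,5-dimethoxyphenyl]-3-hydroxy-6,7,8-trimethoxy-4H-chromen-4-one | COc1cc(-c2oc3c(OC)c(OC)c(OC)c(OCc4ccccc4)c3c(=O)c2O)cc(OCc2ccccc2)c1OC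
F7 | step 11 | {[2,6-bis(benzyloxy)-3,4,5-trimethoxyphenyl]ethynyl}magnesium bromide | Br[Mg]C#Cc1c(OCc2ccccc2)c(OC)c(OC)c(OC)c1OCc1ccccc1
F8 | step 11 | racemic 1-[3-(benzyloxy)-4,5-dimethoxyphenyl]-3-[2,6-bis(benzyloxy)-3,4,5-trimethoxyphenyl]prop-2-yn-1-ol | COc1cc(C(O)C#Cc2c(OCc3ccccc3)c(OC)c(OC)c(OC)c2OCc2ccccc2)cc(OCc2ccccc2)c1OC
F9 | step 11 | 1-[3-(benzyloxy)-4,5-dimethoxyphenyl]-3-[2,6-bis(benzyloxy)-3,4,5-trimethoxyphenyl]prop-2-yn-1-one | COc1cc(C(=O)C#Cc2c(OCc3ccccc3)c(OC)c(OC)c(OC)c2OCc2ccccc2)cc(OCc2ccccc2)c1OC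
F10 | step 11 | (Z)-1-[3-(benzyloxy)-4,5-dimethoxyphenyl]-3-[2,6-bis(benzyloxy)-3,4,5-trimethoxyphenyl]prop-2-yn-1-one oxime (hydroxyl syn to the alkyne) | COc1cc(/C(C#Cc2c(OCc3ccccc3)c(OC)c(OC)c(OC)c2OCc2ccccc2)=N/O)cc(OCc2ccccc2)c1OC
F11 | step 12 | {[2,6-bis(benzyloxy)-3,4,5-trimethoxyphenyl]ethynyl}lithium | [Li]C#Cc1c(OCc2ccccc2)c(OC)c(OC)c(OC)c1OCc1ccccc1
F12 | step 12 | 2-{[2,6-bis(benzyloxy)-3,4,5-trimethoxyphenyl]ethynyl}-4,4,5,5-tetramethyl-1,3,2-dioxaborolane | CC1(C)OB(C#Cc2c(OCc3ccccc3)c(OC)c(OC)c(OC)c2OCc2ccccc2)OC1(C)C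
F13 | step 12 | 3-[3-(benzyloxy)-4,5-dimethoxyphenyl]-5-[2,6-bis(benzyloxy)-3,4,5-trimethoxyphenyl]-4-(4,4,5,5-tetramethyl-1,3,2-dioxaborolan-2-yl)isoxazole | COc1cc(-c2noc(-c3c(OCc4ccccc4)c(OC)c(OC)c(OC)c3OCc3ccccc3)c2B2OC(C)(C)C(C)(C)O2)cc(OCc2ccccc2)c1OC
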